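**Retrosynthetic overview**

1. Feature: in unit B (the 6',7'-dihydroxycoumarin, primed locants) the lactone oxygen O1' is bonded to C8a'. C8a' lies para to the C6' hydroxyl. Once the 6',7'-catechol is raised to its ortho-quinone, C8a' is the β-carbon of the C7'=O/C8'=C8a' enone, so a carboxyl held cis on the C3'=C4' alkene can make C8a'–O1' without a pre-installed oxygen.
2. Disconnections: (a) the O7–benzyl bond (last step); (b) C8a'–O1', the pyranone of unit B, back to the (Z)-2-(coumarin-3-yl)-3-(3,4-dihydroxyphenyl)acrylic acid; (c) C3–C3' by Stille coupling of a 3-bromocoumarin and an α-stannyl cinnamate.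
3. The Z geometry (carboxyl cis to the catechol ring) is not left to a condensation, which would place the two groups trans. It is fixed by syn hydrostannation of an aryl propiolate made from 3,4-dihydroxybenzaldehyde.
4. Unit A comes from syringaldehyde: O-benzylation, bromination at C2, exchange of Br for OH, then bromo-Wittig olefination and lactonisation.
5. Ring order: pyranone of unit A (step 5), temporary dioxole on the catechol (step 6, removed in step 11), pyranone of unit B (step 12).

Key step: step 12

Remark: unprimed locants denote unit A and primed locants unit B, also in the open-chain precursors; Ph3P=C(Br)CO2Et is taken as a catalogue reagent (otherwise made from Ph3P=CHCO2Et and NBS).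

**Step 1**
Reactants: 1 syringaldehyde (4-hydroxy-3,5-dimethoxybenzaldehyde)
Product: 2 4-(benzyloxy)-3,5-dimethoxybenzaldehyde
Conditions: BnBr, K2CO3, DMF, 60 °C
Reagents that add atoms: benzyl bromide BrCc1ccccc1
Why: Williamson etherification of the only phenol caps the future O7 with a group that should tolerate organolithium, palladium coupling, acid and Ag2O and that leaves by hydrogenolysis at the end.

**Step 2**
Reactants: 2 4-(benzyloxy)-3,5-dimethoxybenzaldehyde
Product: 3 4-(benzyloxy)-2-bromo-3,5-dimethoxybenzaldehyde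
Conditions: NBS (1.0 equiv), MeCN, rt, dark
Reagents that add atoms: N-bromosuccinimide O=C1CCC(=O)N1Br
Why: Electrophilic aromatic bromination should give a single monobromide, because C2 and C6 are the only free positions, are equivalent, and are each activated by one ortho and one para methoxy group, while polar dark conditions spare the benzylic CH2.

**Step 3**
Reactants: 3 4-(benzyloxy)-2-bromo-3,5-dimethoxybenzaldehyde
Product: 4 2-[4-(benzyloxy)-2-bromo-3,5-dimethoxyphenyl]-1,3-dioxolane
Conditions: HOCH2CH2OH, p-TsOH (cat.), toluene, reflux, Dean–Stark trap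
Reagents that add atoms: ethylene glycol OCCO
Why: Acid-catalysed acetalisation with azeotropic removal of water masks the aldehyde against n-BuLi and against Dakin-type oxidation in the next step.

**Step 4**
Reactants: 4 2-[4-(benzyloxy)-2-bromo-3,5-dimethoxyphenyl]-1,3-dioxolane
Product: 8 4-(benzyloxy)-2-hydroxy-3,5-dimethoxybenzaldehyde, via aryllithium 5 (not isolated), via lithium aryltrimethoxyborate 6 (not isolated), via phenol acetal 7 (not isolated)
Conditions: n-BuLi, THF, −78 °C; B(OMe)3, −78 °C to rt; 30% H2O2, 0 °C to rt; 2 M HCl, rt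
Reagents that add atoms: hydrogen peroxide OO (phenol oxygen); water O (aldehyde oxygen); n-butyllithium [Li]CCCC and trimethyl borate COB(OC)OC (atoms kept only in 5 and 6)
Why: Bromine–lithium exchange, borylation, oxidative aryl migration from boron to oxygen and acid hydrolysis of the dioxolane form the standard aryl bromide to phenol sequence and place OH on the carbon that becomes C8a.

**Step 5**
Reactants: 8 4-(benzyloxy)-2-hydroxy-3,5-dimethoxybenzaldehyde
Product: 11 7-(benzyloxy)-3-bromo-6,8-dimethoxy-2H-chromen-2-one, via (Z)-bromocinnamate 9 (not isolated), via (E)-bromocinnamate 10 (not isolated)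
Conditions: Ph3P=C(Br)CO2Et, toluene, 110 °C; then PhNEt2, 200 °C
Reagents that add atoms: ethyl bromo(triphenylphosphoranylidene)acetate CCOC(=O)C(Br)=P(c1ccccc1)(c1ccccc1)c1ccccc1
Why: This is the classical high-temperature Wittig olefination and lactonisation of a salicylaldehyde, in which the ortho-hydroxycinnamate isomers interconvert and only 10 (ester cis to the phenol ring) is drained by irreversible loss of ethanol, so bromine reaches C3 without an electrophilic bromination that would attack the activated C5–H.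

**Step 6**
Reactants: 12 3,4-dihydroxybenzaldehyde
Product: 13 2,2-diphenyl-1,3-benzodioxole-5-carbaldehyde
Conditions: Ph2CCl2, Ph2O, 175 °C
Reagents that add atoms: dichlorodiphenylmethane ClC(Cl)(c1ccccc1)c1ccccc1
Why: Double O-alkylation of the catechol by the gem-dichloride ties both hydroxyls into one diphenylmethylene ketal, which tolerates n-BuLi, Bu3SnH, fluoride and palladium and falls off in acid together with a tert-butyl ester.

**Step 7**
Reactants: 13 2,2-diphenyl-1,3-benzodioxole-5-carbaldehyde
Product: 14 5-(2,2-dibromovinyl)-2,2-diphenyl-1,3-benzodioxole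
Conditions: CBr4, PPh3, CH2Cl2, 0 °C
Reagents that add atoms: carbon tetrabromide BrC(Br)(Br)Br
Why: Ramirez dibromoolefination, the first half of the Corey–Fuchs homologation, is a Wittig reaction of in situ Ph3P=CBr2 with a non-enolisable aromatic aldehyde.

**Step 8**
Reactants: 14 5-(2,2-dibromovinyl)-2,2-diphenyl-1,3-benzodioxole
Product: 16 tert-butyl 3-(2,2-diphenyl-1,3-benzodioxol-5-yl)prop-2-ynoate, via lithium acetylide 15 (not isolated)
Conditions: n-BuLi (2.1 equiv), THF, −78 °C; Boc2O, −78 °C to rt; H2O quench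
Reagents that add atoms: di-tert-butyl dicarbonate CC(C)(C)OC(=O)OC(=O)OC(C)(C)C; n-butyllithium [Li]CCCC (lithium kept only in 15)
Why: In the second half of the Corey–Fuchs reaction, bromine–lithium exchange, loss of LiBr with hydride shift and deprotonation give acetylide 15, which Boc2O acylates to the tert-butyl alkynoate.

**Step 9**
Reactants: 16 tert-butyl 3-(2,2-diphenyl-1,3-benzodioxol-5-yl)prop-2-ynoate
Product: 17 tert-butyl (E)-3-(2,2-diphenyl-1,3-benzodioxol-5-yl)-2-(tributylstannyl)prop-2-enoate
Conditions: Bu3SnH, Pd(PPh3)4 (cat.), THF, 0 °C to rt, dark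
Reagents that add atoms: tributyltin hydride CCCC[SnH](CCCC)CCCC
Why: Palladium-catalysed hydrostannation of an alkynoate is a syn addition that puts hydrogen on the aryl-bearing β-carbon and tin on the α-carbon, so the aryl ring and the ester end up cis, the geometry that the lactonisation needs.

**Step 10**
Reactants: 11 7-(benzyloxy)-3-bromo-6,8-dimethoxy-2H-chromen-2-one; 17 tert-butyl (E)-3-(2,2-diphenyl-1,3-benzodioxol-5-yl)-2-(tributylstannyl)prop-2-enoate
Product: 18 tert-butyl (Z)-2-[7-(benzyloxy)-6,8-dimethoxy-2-oxo-2H-chromen-3-yl]-3-(2,2-diphenyl-1,3-benzodioxol-5-yl)prop-2-enoate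
Conditions: Pd(PPh3)4 (cat.), CuI (cat.), CsF, DMF, 45 °C
Reagents that add atoms: none
Why: Stille coupling in its CuI- and fluoride-accelerated form for hindered stannanes should make C3–C3' with retention of the alkene geometry, the activated 3-bromocoumarin adding readily to zerovalent palladium.

**Step 11**
Reactants: 18 tert-butyl (Z)-2-[7-(benzyloxy)-6,8-dimethoxy-2-oxo-2H-chromen-3-yl]-3-(2,2-diphenyl-1,3-benzodioxol-5-yl)prop-2-enoate
Product: 19 (Z)-2-[7-(benzyloxy)-6,8-dimethoxy-2-oxo-2H-chromen-3-yl]-3-(3,4-dihydroxyphenyl)prop-2-enoic acid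
Conditions: TFA–CH2Cl2–H2O, 0 °C to rt, Ar
Reagents that add atoms: none
Why: Under acidolysis the tert-butyl ester leaves as isobutene by alkyl–oxygen cleavage and the ketal hydrolyses through a diphenyl-stabilised oxocarbenium ion, while the lactone, the aryl benzyl ether and the electron-poor trisubstituted alkene should stay untouched in this base-free medium.

**Step 12**
Reactants: 19 (Z)-2-[7-(benzyloxy)-6,8-dimethoxy-2-oxo-2H-chromen-3-yl]-3-(3,4-dihydroxyphenyl)prop-2-enoic acid
Product: 22 7-(benzyloxy)-6',7'-dihydroxy-6,8-dimethoxy-2H,2'H-[3,3'-bichromene]-2,2'-dione (7-O-benzylarteminorin C), via ortho-quinone acid 20 (not isolated), via dienone adduct 21 (not isolated)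
Conditions: Ag2O (1.0 equiv), 4 Å molecular sieves, dry MeCN, high dilution, 0 °C to rt, dark, Ar
Reagents that add atoms: none
Why: Ag2O takes two electrons and two protons from the 3,4-dihydroxyphenyl ring of 19 and, being basic, also ionises the acid; in the resulting ortho-quinone 20 the carboxylate, held next to the ring by the Z alkene, adds to C8a', the β-carbon of the C7'=O/C8'=C8a' enone, to give dienone 21, and loss of H-8a' by enolisation returns the aromatic 6',7'-diol, so the two oxidising equivalents end up in the new C8a'–O1' bond. The closest known reaction type is the oxidative cyclisation of cis-caffeic acid to esculetin (and of dihydrocaffeic acid to its dihydrocoumarin) through the ortho-quinone, the oxygen counterpart of the dopaquinone-to-cyclodopa closure at the same ring position. The pyranone ring of unit B closes in a 6-exo-trig oxa-Michael mode, since the attacked C8'=C8a' bond has only C8a' inside the new ring. No stereocentre is created in 22: C8a' is sp3 only in transient, racemic 21, and the alkene geometry set in step 9 becomes the endocyclic C3'=C4' bond. Chemoselectivity rests on the benzyl cap at O7, which leaves the catechol as the only free phenol unit, on the fully substituted C3', which blocks the radical C–C dimerisation that Ag2O causes with simple caffeates, and on the use of one equivalent of oxidant at high dilution because 22 is again a catechol. Regioselectivity rests on reversibility: 5-exo attack at C4a' gives a spirolactone that has no hydrogen to lose and reopens, attack at C5' would strike the α-carbon of the C6' carbonyl, and only the C8a' adduct is removed irreversibly by aromatisation.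

**Step 13**
Reactants: 22 7-O-benzylarteminorin C
Product: 23 arteminorin C (6',7,7'-trihydroxy-6,8-dimethoxy-2H,2'H-[3,3'-bichromene]-2,2'-dione)
Conditions: H2 (1 atm), 10% Pd/C, THF–MeOH, rt
Reagents that add atoms: none
Why: Catalytic hydrogenolysis of the aryl benzyl ether should be much faster at 1 atm than hydrogenation of the two trisubstituted, fully conjugated C3=C4 bonds of the 3-substituted coumarins.

**Compound list**

1 | syringaldehyde | COc1cc(C=O)cc(OC)c1O | starting material
2 | 4-(benzyloxy)-3,5-dimethoxybenzaldehyde | COc1cc(C=O)cc(OC)c1OCc1ccccc1 | intermediate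
3 | 4-(benzyloxy)-2-bromo-3,5-dimethoxybenzaldehyde | COc1cc(C=O)c(Br)c(OC)c1OCc1ccccc1 | intermediate
4 | 2-[4-(benzyloxy)-2-bromo-3,5-dimethoxyphenyl]-1,3-dioxolane | COc1cc(C2OCCO2)c(Br)c(OC)c1OCc1ccccc1 | intermediate
5 | [3-(benzyloxy)-6-(1,3-dioxolan-2-yl)-2,4-dimethoxyphenyl]lithium | COc1cc(C2OCCO2)c([Li])c(OC)c1OCc1ccccc1 | intermediate
6 | lithium [3-(benzyloxy)-6-(1,3-dioxolan-2-yl)-2,4-dimethoxyphenyl]trimethoxyborate | [Li+].COc1cc(C2OCCO2)c([B-](OC)(OC)OC)c(OC)c1OCc1ccccc1 | intermediate
7 | 3-(benzyloxy)-6-(1,3-dioxolan-2-yl)-2,4-dimethoxyphenol | COc1cc(C2OCCO2)c(O)c(OC)c1OCc1ccccc1 | intermediate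
8 | 4-(benzyloxy)-2-hydroxy-3,5-dimethoxybenzaldehyde | COc1cc(C=O)c(O)c(OC)c1OCc1ccccc1 | intermediate
9 | ethyl (Z)-3-[4-(benzyloxy)-2-hydroxy-3,5-dimethoxyphenyl]-2-bromoprop-2-enoate | CCOC(=O)/C(Br)=C/c1cc(OC)c(OCc2ccccc2)c(OC)c1O | intermediate
10 | ethyl (E)-3-[4-(benzyloxy)-2-hydroxy-3,5-dimethoxyphenyl]-2-bromoprop-2-enoate | CCOC(=O)/C(Br)=C\c1cc(OC)c(OCc2ccccc2)c(OC)c1O | intermediate
11 | 7-(benzyloxy)-3-bromo-6,8-dimethoxy-2H-chromen-2-one | COc1cc2cc(Br)c(=O)oc2c(OC)c1OCc1ccccc1 | intermediate
12 | 3,4-dihydroxybenzaldehyde | O=Cc1ccc(O)c(O)c1 | starting material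
13 | 2,2-diphenyl-1,3-benzodioxole-5-carbaldehyde | O=Cc1ccc2c(c1)OC(c1ccccc1)(c1ccccc1)O2 | intermediate
14 | 5-(2,2-dibromovinyl)-2,2-diphenyl-1,3-benzodioxole | BrC(Br)=Cc1ccc2c(c1)OC(c1ccccc1)(c1ccccc1)O2 | intermediate
15 | [(2,2-diphenyl-1,3-benzodioxol-5-yl)ethynyl]lithium | [Li]C#Cc1ccc2c(c1)OC(c1ccccc1)(c1ccccc1)O2 | intermediate
16 | tert-butyl 3-(2,2-diphenyl-1,3-benzodioxol-5-yl)prop-2-ynoate | CC(C)(C)OC(=O)C#Cc1ccc2c(c1)OC(c1ccccc1)(c1ccccc1)O2 | intermediate
17 | tert-butyl (E)-3-(2,2-diphenyl-1,3-benzodioxol-5-yl)-2-(tributylstannyl)prop-2-enoate | CCCC[Sn](CCCC)(CCCC)/C(C(=O)OC(C)(C)C)=C/c1ccc2c(c1)OC(c1ccccc1)(c1ccccc1)O2 | intermediate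
18 | tert-butyl (Z)-2-[7-(benzyloxy)-6,8-dimethoxy-2-oxo-2H-chromen-3-yl]-3-(2,2-diphenyl-1,3-benzodioxol-5-yl)prop-2-enoate | CC(C)(C)OC(=O)/C(c1cc2cc(OC)c(OCc3ccccc3)c(OC)c2oc1=O)=C\c1ccc2c(c1)OC(c1ccccc1)(c1ccccc1)O2 | intermediate
19 | (Z)-2-[7-(benzyloxy)-6,8-dimethoxy-2-oxo-2H-chromen-3-yl]-3-(3,4-dihydroxyphenyl)prop-2-enoic acid | O=C(O)/C(c1cc2cc(OC)c(OCc3ccccc3)c(OC)c2oc1=O)=C\c1ccc(O)c(O)c1 | intermediate
20 | (Z)-2-[7-(benzyloxy)-6,8-dimethoxy-2-oxo-2H-chromen-3-yl]-3-(3,4-dioxocyclohexa-1,5-dien-1-yl)prop-2-enoic acid | O=C(O)/C(c1cc2cc(OC)c(OCc3ccccc3)c(OC)c2oc1=O)=C\C1=CC(=O)C(=O)C=C1 | intermediate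
21 | 7-(benzyloxy)-7'-hydroxy-6,8-dimethoxy-8a'H-[3,3'-bichromene]-2,2',6'-trione (racemic at C8a', transient) | COc1cc2cc(C3=CC4=CC(=O)C(O)=CC4OC3=O)c(=O)oc2c(OC)c1OCc1ccccc1 | intermediate
22 | 7-(benzyloxy)-6',7'-dihydroxy-6,8-dimethoxy-2H,2'H-[3,3'-bichromene]-2,2'-dione | COc1cc2cc(-c3cc4cc(O)c(O)cc4oc3=O)c(=O)oc2c(OC)c1OCc1ccccc1 | intermediate
23 | arteminorin C | COc1cc2cc(-c3cc4cc(O)c(O)cc4oc3=O)c(=O)oc2c(OC)c1O | target

**Step count**

Total step count: 13. Longest linear sequence: 9 (steps 1–5 and 10–13). The unit B arm (steps 6–9) joins at step 10.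

**Steps most likely to fail**

1. **Step 12.** The ortho-quinone may be consumed by intermolecular addition, redox exchange and oligomerisation faster than the carboxylate closes. The product is again a catechol and may be oxidised further.
   - Fallback principle: the oxygen at C8a' is bought instead of made. The fallback sets out from 8 and comes back at 22.
   - Perkin-type condensation of 8 with succinic anhydride and disodium succinate (NaO2CCH2CH2CO2Na) in the melt at 170–180 °C should give [7-(benzyloxy)-6,8-dimethoxy-2-oxo-2H-chromen-3-yl]acetic acid F1.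
   - Perkin–Oglialoro condensation of this acid with commercial 2,4,5-trihydroxybenzaldehyde in Ac2O/Et3N at 110 °C acetylates the phenols, condenses and lactonises through the ortho oxygen. It should give 7-(benzyloxy)-6,8-dimethoxy-2,2'-dioxo-2H,2'H-[3,3'-bichromene]-6',7'-diyl diacetate F2.
   - Acid methanolysis (HCl, MeOH, reflux, Ar) removes the two acetates and gives 22.

2. **Step 10.** Transmetalation at the hindered, electron-poor α-stannyl acrylate carbon may be slow. Protodestannylation, homocoupling or erosion of the alkene geometry could then take over.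
   - Fallback principle: the polarity of the two partners is reversed. The fallback sets out from 17 and 11 and comes back at 18.
   - Iododestannylation of 17 (I2, CH2Cl2, 0 °C, retention) should give tert-butyl (E)-3-(2,2-diphenyl-1,3-benzodioxol-5-yl)-2-iodoprop-2-enoate F3.
   - Miyaura borylation of 11 (B2pin2, PdCl2(dppf), KOAc, dioxane, 80 °C) should give 7-(benzyloxy)-6,8-dimethoxy-3-(4,4,5,5-tetramethyl-1,3,2-dioxaborolan-2-yl)-2H-chromen-2-one F4.
   - Suzuki–Miyaura coupling of the two (Pd(PPh3)4, K3PO4, dioxane–H2O, 60 °C) proceeds with retention at the iodoalkene and gives 18.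

3. **Step 5.** The weakly nucleophilic bromo ylide may add sluggishly to the electron-rich, hydrogen-bonded aldehyde. The olefination favours the isomer with the ester trans to the phenol ring, so lactonisation may stall or be overtaken by ring closure of the phenol oxygen onto the brominated carbon.
   - Fallback principle: the coumarin is closed first and the halogen is placed through nitrogen. The fallback sets out from 8 and comes back at 11.
   - Erlenmeyer-type Perkin condensation of 8 with N-acetylglycine (Ac2O, NaOAc, 110 °C) should give N-[7-(benzyloxy)-6,8-dimethoxy-2-oxo-2H-chromen-3-yl]acetamide F5.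
   - Hydrolysis (aq. HCl, EtOH, reflux, short time) should give 3-amino-7-(benzyloxy)-6,8-dimethoxy-2H-chromen-2-one F6.
   - Diazotisation (NaNO2, aq. HBr, 0 °C) gives 7-(benzyloxy)-6,8-dimethoxy-2-oxo-2H-chromene-3-diazonium bromide F7, and a Sandmeyer reaction with CuBr gives 11.

**Further compounds**

F1 | step 12 | [7-(benzyloxy)-6,8-dimethoxy-2-oxo-2H-chromen-3-yl]acetic acid | COc1cc2cc(CC(=O)O)c(=O)oc2c(OC)c1OCc1ccccc1
F2 | step 12 | 7-(benzyloxy)-6,8-dimethoxy-2,2'-dioxo-2H,2'H-[3,3'-bichromene]-6',7'-diyl diacetate | COc1cc2cc(-c3cc4cc(OC(C)=O)c(OC(C)=O)cc4oc3=O)c(=O)oc2c(OC)c1OCc1ccccc1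
F3 | step 10 | tert-butyl (E)-3-(2,2-diphenyl-1,3-benzodioxol-5-yl)-2-iodoprop-2-enoate | CC(C)(C)OC(=O)/C(I)=C\c1ccc2c(c1)OC(c1ccccc1)(c1ccccc1)O2
F4 | step 10 | 7-(benzyloxy)-6,8-dimethoxy-3-(4,4,5,5-tetramethyl-1,3,2-dioxaborolan-2-yl)-2H-chromen-2-one | COc1cc2cc(B3OC(C)(C)C(C)(C)O3)c(=O)oc2c(OC)c1OCc1ccccc1
F5 | step 5 | N-[7-(benzyloxy)-6,8-dimethoxy-2-oxo-2H-chromen-3-yl]acetamide | COc1cc2cc(NC(C)=O)c(=O)oc2c(OC)c1OCc1ccccc1
F6 | step 5 | 3-amino-7-(benzyloxy)-6,8-dimethoxy-2H-chromen-2-one | COc1cc2cc(N)c(=O)oc2c(OC)c1OCc1ccccc1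
F7 | step 5 | 7-(benzyloxy)-6,8-dimethoxy-2-oxo-2H-chromene-3-diazonium bromide | COc1cc2cc([N+]#N)c(=O)oc2c(OC)c1OCc1ccccc1.[Br-]
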